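**Strategy**

Everything rests on a ring switch. In the target, the pyranone oxygen O1 sits on C8a between the acyl-bearing C4a and C8, whose hexanoic acid chain can reach it. O1 and the carboxyl group are therefore stored together as a six-membered aryl lactone (a 4-propyldihydrocoumarin) that carries a 3-methylbut-2-enoyl group on the neighbouring carbon and benzyl ethers on the other two oxygens. Hydroxide opens the lactone and the freed phenoxide closes the 2,2-dimethylchromanone by O1–C2 bond formation, which releases the acid and fixes the regiochemistry in one operation. Reductive alkylation with an enantiopure cyclobutane aldehyde and asymmetric dearomative prenylation at C6 complete the target.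

Key step: step 8

Remark: 24 is drawn as the 5-hydroxy-4,7-dioxo tautomer of an enolised β-triketone; the tautomers equilibrate, so the constitution, not the tautomer, is the goal.
Remark: the ligand antipodes named in steps 3 and 6 are those expected by analogy to give the stated configurations; the mirror-image ligand would be used if the sense of induction is opposite.

**Route**

Step 1
Reactants: 1 isobutyraldehyde (2-methylpropanal); 2 pyrrolidine; 3 methyl acrylate
Product: 5 methyl 3,3-dimethyl-2-(pyrrolidin-1-yl)cyclobutane-1-carboxylate (racemic cis/trans mixture), via enamine 4 (not isolated)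
Conditions: 1 + 2 (1.0 equiv), 4 Å MS, MeCN, 0 °C to rt; then 3 (1.2 equiv), 85 °C, sealed tube
Reagents that add atoms: none
Why: The enamine formed by condensation adds through its β-carbon to the acrylate and the resulting iminium ester enolate closes the four-membered ring (thermal enamine–acrylate [2+2] cycloaddition, a stepwise Michael–Mannich sequence), Stork alkylation being blocked because the enamine β-carbon carries no hydrogen; the stereocentres formed are removed in step 2.

Step 2
Reactants: 5 methyl 3,3-dimethyl-2-(pyrrolidin-1-yl)cyclobutane-1-carboxylate; 6 iodomethane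
Product: 8 methyl 3,3-dimethylcyclobut-1-ene-1-carboxylate, via N-methylpyrrolidinium iodide 7 (not isolated)
Conditions: MeI, MeCN, rt; then K2CO3, H2O/Et2O, rt
Reagents that add atoms: none
Why: N-Methylation and Hofmann-type E1cB elimination of 1-methylpyrrolidine from the β-ammonio ester should give the conjugated cyclobutene, because the only acidic β-hydrogen is the one α to the ester.

Step 3
Reactants: 8 methyl 3,3-dimethylcyclobut-1-ene-1-carboxylate; 9 isopropenylboronic acid pinacol ester
Product: 11 methyl (1R,2R)-3,3-dimethyl-2-(prop-1-en-2-yl)cyclobutane-1-carboxylate (trans), via cis ester 10 (not isolated)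
Conditions: [RhCl(C2H4)2]2 (2.5 mol %), (S,S)-2,5-diphenylbicyclo[2.2.2]octa-2,5-diene (5.5 mol %), KOH (20 mol %), 1,4-dioxane/H2O 10:1, 50 °C; then NaOMe (20 mol %), MeOH, rt
Reagents that add atoms: none
Why: Rhodium-catalysed asymmetric 1,4-addition of an alkenylboron reagent (Hayashi–Miyaura reaction), of the kind known for cyclobut-1-ene carboxylates, should deliver the isopropenyl group to one enantioface of the strained alkene under control of the chiral diene ligand (C2 set as R), and methoxide equilibration then converts the kinetically protonated cis ester into the more stable trans (1R,2R) ester.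

Step 4
Reactants: 11 methyl (1R,2R)-3,3-dimethyl-2-(prop-1-en-2-yl)cyclobutane-1-carboxylate
Product: 12 (1R,2R)-3,3-dimethyl-2-(prop-1-en-2-yl)cyclobutane-1-carbaldehyde
Conditions: DIBAL-H (1.1 equiv), CH2Cl2, −78 °C; Rochelle salt work-up
Reagents that add atoms: none
Why: DIBAL-H partial reduction of an ester stops at the aluminium hemiacetal at −78 °C and gives the aldehyde on work-up, whose α-centre is already the thermodynamically preferred trans one.

Step 5
Reactants: 13 5,7-dihydroxy-4-propyl-2H-chromen-2-one (5,7-dihydroxy-4-propylcoumarin)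
Product: 14 5,7-bis(benzyloxy)-4-propyl-2H-chromen-2-one
Conditions: BnBr (2.5 equiv), K2CO3, DMF, 60 °C
Reagents that add atoms: benzyl bromide, BrCc1ccccc1
Why: Williamson etherification of both phenols, which blocks O5 and O7 so that they cannot direct the acylation of step 7 or compete in step 8.

Step 6
Reactants: 14 5,7-bis(benzyloxy)-4-propyl-2H-chromen-2-one
Product: 15 (4R)-5,7-bis(benzyloxy)-4-propyl-3,4-dihydro-2H-chromen-2-one
Conditions: Cu(OAc)2·H2O (3 mol %), (S)-DTBM-SEGPHOS (3 mol %), (EtO)2MeSiH (3 equiv), t-BuOH (1.5 equiv), toluene, rt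
Reagents that add atoms: none
Why: Copper hydride-catalysed asymmetric conjugate reduction of a β,β-disubstituted unsaturated lactone, as known for coumarins, in which the bisphosphine–copper hydride adds hydride to one face of C4 (aryl ring versus propyl) and so sets the 4R centre; benzyl ethers are inert.

Step 7
Reactants: 15 (4R)-5,7-bis(benzyloxy)-4-propyl-3,4-dihydro-2H-chromen-2-one; 16 3-methylbut-2-enoic acid
Product: 17 (4R)-5,7-bis(benzyloxy)-8-(3-methylbut-2-enoyl)-4-propyl-3,4-dihydro-2H-chromen-2-one
Conditions: 16 (1.5 equiv), (CF3CO)2O (2.5 equiv), 85% H3PO4 (cat.), CH2Cl2, 0 °C to rt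
Reagents that add atoms: none
Why: Friedel–Crafts acylation by the mixed trifluoroacetic anhydride should go to C8, which is para to the 5-benzyloxy group and flanked by only one benzyloxy group whereas C6 lies between two, and it avoids metal halide Lewis acids that would cleave benzyl ethers.

Step 8
Reactants: 17 (4R)-5,7-bis(benzyloxy)-8-(3-methylbut-2-enoyl)-4-propyl-3,4-dihydro-2H-chromen-2-one
Product: 19 (3R)-3-[5,7-bis(benzyloxy)-2,2-dimethyl-4-oxo-3,4-dihydro-2H-chromen-8-yl]hexanoic acid, via ring-opened phenoxide acid 18 (not isolated)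
Conditions: LiOH·H2O (4 equiv), THF/H2O 3:1, rt; then 1 M HCl to pH 3
Reagents that add atoms: lithium hydroxide, [Li+].[OH-]
Why: Hydroxide opens the aryl lactone of 17 by acyl substitution, giving the carboxylate and the C8a phenoxide of 18; this phenoxide, which lies ortho to the 3-methylbut-2-enoyl group, adds to its β-carbon (intramolecular oxa-Michael addition) and protonation of the enolate gives the 2,2-dimethylchroman-4-one with the hexanoic acid chain set free. The closest known reaction types are the base-mediated cyclisation of 2-hydroxyaryl 2-methylprop-1-enyl ketones to 2,2-dimethylchromanones and the saponification of dihydrocoumarins, here run as one cascade. The pyranone ring closes in the 6-endo-trig mode by O1–C2 bond formation. No stereocentre is formed (C2 carries two methyl groups) and the benzylic centre of the side chain, which has no acidic hydrogen, keeps its R configuration. The step needs regioselectivity among the three ring oxygens, and the substrate secures it: O5 and O7 are benzyl ethers, so only the oxygen released from the lactone, the one next to the side-chain carbon, can attack. Once this oxygen is built into the pyranone ring the lactone cannot re-form on acidification, which pulls the equilibria to 19.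

Step 9
Reactants: 19 (3R)-3-[5,7-bis(benzyloxy)-2,2-dimethyl-4-oxo-3,4-dihydro-2H-chromen-8-yl]hexanoic acid
Product: 20 (3R)-3-(5,7-dihydroxy-2,2-dimethyl-4-oxo-3,4-dihydro-2H-chromen-8-yl)hexanoic acid
Conditions: H2 (1 atm), 10% Pd/C (palladium on carbon), EtOAc/MeOH, rt
Reagents that add atoms: none
Why: Hydrogenolysis of the two benzyl ethers over palladium at one atmosphere leaves the aryl ketone untouched and is placed before any alkene enters the molecule; the product is used directly as the open hydroxy acid.

Step 10
Reactants: 20 (3R)-3-(5,7-dihydroxy-2,2-dimethyl-4-oxo-3,4-dihydro-2H-chromen-8-yl)hexanoic acid; 12 (1R,2R)-3,3-dimethyl-2-(prop-1-en-2-yl)cyclobutane-1-carbaldehyde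
Product: 22 (3R)-3-[6-{[(1S,2R)-3,3-dimethyl-2-(prop-1-en-2-yl)cyclobutyl]methyl}-5,7-dihydroxy-2,2-dimethyl-4-oxo-3,4-dihydro-2H-chromen-8-yl]hexanoic acid, via ortho-quinone methide 21 (not isolated)
Conditions: 12 (1.2 equiv), L-proline (20 mol %), Hantzsch ester (diethyl 2,6-dimethyl-1,4-dihydropyridine-3,5-dicarboxylate, 1.2 equiv), CH2Cl2/EtOH, rt
Reagents that add atoms: none
Why: Three-component reductive alkylation: proline-mediated Mannich/Knoevenagel-type condensation of the aldehyde at C6, the only unsubstituted ring carbon, gives an ortho-quinone methide that accepts hydride from the Hantzsch ester, a reagent that reduces neither the aldehyde nor the alkenes; the cyclobutane centre next to the aldehyde is the stable trans one and the other stereocentres are untouched.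

Step 11
Reactants: 22 (3R)-3-[6-{[(1S,2R)-3,3-dimethyl-2-(prop-1-en-2-yl)cyclobutyl]methyl}-5,7-dihydroxy-2,2-dimethyl-4-oxo-3,4-dihydro-2H-chromen-8-yl]hexanoic acid; 23 3-methylbut-2-en-1-yl acetate (prenyl acetate)
Product: 24 (3R)-3-[(6R)-6-{[(1S,2R)-3,3-dimethyl-2-(prop-1-en-2-yl)cyclobutyl]methyl}-5-hydroxy-2,2-dimethyl-6-(3-methylbut-2-en-1-yl)-4,7-dioxo-3,4,6,7-tetrahydro-2H-chromen-8-yl]hexanoic acid
Conditions: 23 (1.5 equiv), Pd2(dba)3·CHCl3 (2.5 mol %), DACH-phenyl Trost ligand (7.5 mol %, enantiomer giving 6R), Cs2CO3 (2.5 equiv), THF, 0 °C to rt; then aq. citric acid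
Reagents that add atoms: none
Why: Palladium-catalysed asymmetric allylic dearomatisation (Tsuji–Trost reaction): the phenoxide attacks the unsubstituted terminus of the π-prenyl palladium complex through C6, which lies between two oxygen-bearing carbons and is less hindered than C8 with its α-branched chain, the chiral ligand choosing the face of C6 (6R quaternary centre), while O-prenyl by-products and the prenyl ester re-ionise and drain into the C-alkylated product.

**Compound list**

1 | isobutyraldehyde (2-methylpropanal) | CC(C)C=O | starting material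
2 | pyrrolidine | C1CCNC1 | starting material
3 | methyl acrylate | C=CC(=O)OC | starting material
4 | 1-(2-methylprop-1-en-1-yl)pyrrolidine (enamine, not isolated) | CC(C)=CN1CCCC1 | intermediate
5 | methyl 3,3-dimethyl-2-(pyrrolidin-1-yl)cyclobutane-1-carboxylate (racemic cis/trans mixture) | COC(=O)C1CC(C)(C)C1N1CCCC1 | intermediate
6 | iodomethane | CI | starting material
7 | 1-[2-(methoxycarbonyl)-4,4-dimethylcyclobutyl]-1-methylpyrrolidin-1-ium iodide (not isolated) | COC(=O)C1CC(C)(C)C1[N+]1(C)CCCC1.[I-] | intermediate
8 | methyl 3,3-dimethylcyclobut-1-ene-1-carboxylate | COC(=O)C1=CC(C)(C)C1 | intermediate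
9 | isopropenylboronic acid pinacol ester (4,4,5,5-tetramethyl-2-(prop-1-en-2-yl)-1,3,2-dioxaborolane) | CC(=C)B1OC(C)(C)C(C)(C)O1 | starting material
10 | methyl (1S,2R)-3,3-dimethyl-2-(prop-1-en-2-yl)cyclobutane-1-carboxylate (cis, not isolated) | C=C(C)[C@H]1[C@@H](C(=O)OC)CC1(C)C | intermediate
11 | methyl (1R,2R)-3,3-dimethyl-2-(prop-1-en-2-yl)cyclobutane-1-carboxylate (trans) | C=C(C)[C@H]1[C@H](C(=O)OC)CC1(C)C | intermediate
12 | (1R,2R)-3,3-dimethyl-2-(prop-1-en-2-yl)cyclobutane-1-carbaldehyde (trans) | C=C(C)[C@H]1[C@H](C=O)CC1(C)C | intermediate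
13 | 5,7-dihydroxy-4-propyl-2H-chromen-2-one | CCCC1=CC(=O)Oc2cc(O)cc(O)c12 | starting material
14 | 5,7-bis(benzyloxy)-4-propyl-2H-chromen-2-one | CCCC1=CC(=O)Oc2cc(OCc3ccccc3)cc(OCc3ccccc3)c12 | intermediate
15 | (4R)-5,7-bis(benzyloxy)-4-propyl-3,4-dihydro-2H-chromen-2-one | CCC[C@@H]1CC(=O)Oc2cc(OCc3ccccc3)cc(OCc3ccccc3)c12 | intermediate
16 | 3-methylbut-2-enoic acid | CC(C)=CC(=O)O | starting material
17 | (4R)-5,7-bis(benzyloxy)-8-(3-methylbut-2-enoyl)-4-propyl-3,4-dihydro-2H-chromen-2-one | CCC[C@@H]1CC(=O)Oc2c(C(=O)C=C(C)C)c(OCc3ccccc3)cc(OCc3ccccc3)c12 | intermediate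
18 | (3R)-3-[4,6-bis(benzyloxy)-2-hydroxy-3-(3-methylbut-2-enoyl)phenyl]hexanoic acid (present as its dilithium salt, not isolated) | CCC[C@H](CC(=O)O)c1c(O)c(C(=O)C=C(C)C)c(OCc2ccccc2)cc1OCc1ccccc1 | intermediate
19 | (3R)-3-[5,7-bis(benzyloxy)-2,2-dimethyl-4-oxo-3,4-dihydro-2H-chromen-8-yl]hexanoic acid | CCC[C@H](CC(=O)O)c1c(OCc2ccccc2)cc(OCc2ccccc2)c2C(=O)CC(C)(C)Oc12 | intermediate
20 | (3R)-3-(5,7-dihydroxy-2,2-dimethyl-4-oxo-3,4-dihydro-2H-chromen-8-yl)hexanoic acid | CCC[C@H](CC(=O)O)c1c(O)cc(O)c2C(=O)CC(C)(C)Oc12 | intermediate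
21 | ortho-quinone methide of 22: 6-(cyclobutylmethylidene)-5-hydroxy-4,7-dioxo tautomer, cyclobutane and side-chain centres as in 22 (not isolated) | C=C(C)[C@H]1[C@H](C=C2C(=O)C([C@H](CCC)CC(=O)O)=C3OC(C)(C)CC(=O)C3=C2O)CC1(C)C | intermediate
22 | (3R)-3-[6-{[(1S,2R)-3,3-dimethyl-2-(prop-1-en-2-yl)cyclobutyl]methyl}-5,7-dihydroxy-2,2-dimethyl-4-oxo-3,4-dihydro-2H-chromen-8-yl]hexanoic acid | C=C(C)[C@H]1[C@H](Cc2c(O)c([C@H](CCC)CC(=O)O)c3OC(C)(C)CC(=O)c3c2O)CC1(C)C | intermediate
23 | 3-methylbut-2-en-1-yl acetate (prenyl acetate) | CC(C)=CCOC(C)=O | starting material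
24 | (3R)-3-[(6R)-6-{[(1S,2R)-3,3-dimethyl-2-(prop-1-en-2-yl)cyclobutyl]methyl}-5-hydroxy-2,2-dimethyl-6-(3-methylbut-2-en-1-yl)-4,7-dioxo-3,4,6,7-tetrahydro-2H-chromen-8-yl]hexanoic acid | C=C(C)[C@H]1[C@H](C[C@]2(CC=C(C)C)C(=O)C([C@H](CCC)CC(=O)O)=C3OC(C)(C)CC(=O)C3=C2O)CC1(C)C | target

**Summary**

Total step count: 11.
Longest linear sequence: 7 steps (13 to 24, steps 5 to 11); the cyclobutane aldehyde 12 is made in 4 steps and joins at step 10.

**Steps most likely to fail, with fallbacks**

Step 11. The chiral π-allyl complex may discriminate poorly between the two faces of C6, and part of the material may be diverted to C8- or O-prenylation. The fallback gives up catalyst control. It sets out from 22 and uses the classical dearomative C-prenylation of acylphloroglucinols with prenyl bromide in aqueous KOH at 0 °C, an SN2 alkylation of the phenoxide in water that favours carbon attack. This should give the C6-quaternary acid as both epimers, 24 and the (6S)-epimer F1. The two are diastereomers and would be separated by preparative reversed-phase HPLC, which brings the route back at 24.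

Step 3. Carbometalation at the β-carbon next to the quaternary centre may be slow, so that protodeboronation of the alkenylboron reagent wins, and enantioface discrimination may be weak. The fallback sets out from 8 and replaces asymmetric catalysis by a racemic addition and a covalent resolution. Copper-catalysed conjugate addition of isopropenylmagnesium bromide (CuBr·SMe2, TMSCl, THF, −78 °C) followed by NaOMe/MeOH should give the racemic trans ester F2. LiOH saponification gives the racemic trans acid F3. Acylation of lithiated (S)-4-benzyl-1,3-oxazolidin-2-one with the pivaloyl mixed anhydride of F3 gives two diastereomeric imides, the (1R,2R)-acyl imide F4 and the (1S,2S)-acyl imide F5, which are separated by chromatography. Methanolysis of F4 (NaOMe, MeOH, 0 °C) brings the route back at 11.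

Step 6. Hydride delivery next to the peri benzyloxy group may be slow and the enantiofacial control incomplete. The fallback sets out from 14 and separates instead of inducing. Conjugate reduction with an achiral copper hydride (Cu(OAc)2·H2O, 1,2-bis(diphenylphosphino)benzene, (EtO)2MeSiH, t-BuOH) should give the racemic dihydrocoumarin F6. Resolution by preparative chromatography on a cellulose tris(3,5-dimethylphenylcarbamate) stationary phase gives the (4R)-enantiomer and brings the route back at 15.

**Further compounds**

F1 | step 11 | (3R)-3-[(6S)-6-{[(1S,2R)-3,3-dimethyl-2-(prop-1-en-2-yl)cyclobutyl]methyl}-5-hydroxy-2,2-dimethyl-6-(3-methylbut-2-en-1-yl)-4,7-dioxo-3,4,6,7-tetrahydro-2H-chromen-8-yl]hexanoic acid (C6 epimer of 24) | C=C(C)[C@H]1[C@H](C[C@@]2(CC=C(C)C)C(=O)C([C@H](CCC)CC(=O)O)=C3OC(C)(C)CC(=O)C3=C2O)CC1(C)C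
F2 | step 3 | methyl trans-3,3-dimethyl-2-(prop-1-en-2-yl)cyclobutane-1-carboxylate (racemic) | C=C(C)C1C(C(=O)OC)CC1(C)C
F3 | step 3 | trans-3,3-dimethyl-2-(prop-1-en-2-yl)cyclobutane-1-carboxylic acid (racemic) | C=C(C)C1C(C(=O)O)CC1(C)C
F4 | step 3 | (4S)-4-benzyl-3-{[(1R,2R)-3,3-dimethyl-2-(prop-1-en-2-yl)cyclobutyl]carbonyl}-1,3-oxazolidin-2-one | C=C(C)[C@H]1[C@H](C(=O)N2[C@@H](Cc3ccccc3)COC2=O)CC1(C)C
F5 | step 3 | (4S)-4-benzyl-3-{[(1S,2S)-3,3-dimethyl-2-(prop-1-en-2-yl)cyclobutyl]carbonyl}-1,3-oxazolidin-2-one (discarded diastereomer) | C=C(C)[C@@H]1[C@@H](C(=O)N2[C@@H](Cc3ccccc3)COC2=O)CC1(C)C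
F6 | step 6 | 5,7-bis(benzyloxy)-4-propyl-3,4-dihydro-2H-chromen-2-one (racemic) | CCCC1CC(=O)Oc2cc(OCc3ccccc3)cc(OCc3ccccc3)c12
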